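**Assumption:** the two ring-fusion centres in the SMILES are read as (6aR,11aR), cis-fused; compounds 1 and 7 are taken as catalogue chemicals.

## Retrosynthetic overview

1. Lespecyrtin E3 (24) ⇐ acid-triggered SN1 closure of the dihydrofuran ring (O11–C11a) with loss of three MOM groups from the cis-(3R,4R)-isoflavan-4-ol 22.
2. 22 ⇐ ketoreductase-catalysed dynamic reductive kinetic resolution of racemic isoflavanone 21 (sets both stereocentres) ⇐ 1,4-reduction of isoflavone 19.
3. 19 ⇐ Suzuki–Miyaura coupling (C3–C1′) of 3-iodochromone 6 with chromenylboronate 18.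
4. 6 ⇐ enaminone/iodine cyclisation (γ-pyrone ring), with the prenyl group from Stille allylation plus cross-metathesis. 18 ⇐ three successive Br–Li exchanges on MOM-protected tribromoresorcinol (prenyl, OH, Bpin) plus a propargyl-ether Claisen/oxa-6π annulation (2H-pyran ring).
5. Ring order: γ-pyrone (step 4) and 2H-pyran (step 10) in separate branches, union (step 12), dihydrofuran last (step 15).

## Route

**Step 1**
Reactants: 1 1-(5-bromo-2,4-dihydroxyphenyl)ethan-1-one
Product: 2 1-[5-bromo-2-hydroxy-4-(methoxymethoxy)phenyl]ethan-1-one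
Conditions: MOMCl (1.1 equiv), K2CO3, acetone, 0 °C to rt
Reagents that add atoms: chloromethyl methyl ether (MOMCl), COCCl
Why: Williamson-type O-alkylation (MOM protection) takes only the 4-OH because the 2-OH is tied up in a hydrogen bond to the ketone.

**Step 2**
Reactants: 2 1-[5-bromo-2-hydroxy-4-(methoxymethoxy)phenyl]ethan-1-one
Product: 3 1-[2-hydroxy-4-(methoxymethoxy)-5-(prop-2-en-1-yl)phenyl]ethan-1-one
Conditions: allylSnBu3 (1.3 equiv), Pd(PPh3)4 (5 mol %), DMF, 95 °C
Reagents that add atoms: allyltributylstannane, C=CC[Sn](CCCC)(CCCC)CCCC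
Why: Stille cross-coupling of the aryl bromide is neutral and tolerates phenol, ketone and acetal, and an allyl group cannot give the α/γ isomer mixtures that prenyl-metal reagents can.

**Step 3**
Reactants: 3 1-[2-hydroxy-4-(methoxymethoxy)-5-(prop-2-en-1-yl)phenyl]ethan-1-one
Product: 4 (2E)-3-(dimethylamino)-1-[2-hydroxy-4-(methoxymethoxy)-5-(prop-2-en-1-yl)phenyl]prop-2-en-1-one
Conditions: Me2NCH(OMe)2 (2 equiv), toluene, 90 °C
Reagents that add atoms: N,N-dimethylformamide dimethyl acetal, COC(OC)N(C)C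
Why: condensation of the methyl ketone with the amide acetal (enaminone formation) is the standard entry to chromones from 2-hydroxyacetophenones.

**Step 4**
Reactants: 4 (2E)-3-(dimethylamino)-1-[2-hydroxy-4-(methoxymethoxy)-5-(prop-2-en-1-yl)phenyl]prop-2-en-1-one
Product: 5 3-iodo-7-(methoxymethoxy)-6-(prop-2-en-1-yl)-4H-chromen-4-one
Conditions: I2 (1.2 equiv), pyridine (1.2 equiv), CHCl3, 0 °C to rt; aq Na2S2O3 wash
Reagents that add atoms: iodine, II
Why: iodine-mediated enaminone cyclisation (α-iodination, 6-endo attack of the phenol, loss of dimethylamine) closes the γ-pyrone ring and installs the C3 iodide, the enaminone reacting far faster with iodine than the terminal alkene.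

**Step 5**
Reactants: 5 3-iodo-7-(methoxymethoxy)-6-(prop-2-en-1-yl)-4H-chromen-4-one
Product: 6 3-iodo-7-(methoxymethoxy)-6-(3-methylbut-2-en-1-yl)-4H-chromen-4-one
Conditions: Grubbs II (5 mol %), 2-methyl-2-butene (excess), CH2Cl2, 40 °C
Reagents that add atoms: 2-methyl-2-butene, CC=C(C)C
Why: olefin cross-metathesis of a terminal allyl group with 2-methyl-2-butene is a dependable route to a prenyl group, and the iodinated trisubstituted pyrone alkene is inert to the Ru carbene.

**Step 6**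
Reactants: 7 2,4,6-tribromobenzene-1,3-diol
Product: 8 1,3,5-tribromo-2,4-bis(methoxymethoxy)benzene
Conditions: MOMCl (2.5 equiv), i-Pr2NEt (3 equiv), CH2Cl2, 0 °C to rt
Reagents that add atoms: chloromethyl methyl ether (MOMCl), COCCl
Why: MOM acetal protection of both acidic phenols gives ethers that survive organolithiums and chelate lithium at their ortho positions.

**Step 7**
Reactants: 8 1,3,5-tribromo-2,4-bis(methoxymethoxy)benzene
Product: 10 1,5-dibromo-2,4-bis(methoxymethoxy)-3-(3-methylbut-2-en-1-yl)benzene, via aryllithium 9 (not isolated)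
Conditions: n-BuLi (1.0 equiv), THF, −78 °C; CuBr·SMe2 (0.2 equiv), prenyl bromide (1.3 equiv), −78 to 0 °C
Reagents that add atoms: prenyl bromide (1-bromo-3-methylbut-2-ene), CC(C)=CCBr
Why: bromine–lithium exchange goes to the bromine flanked by two OMOM groups (doubly chelated, inductively most stabilised aryllithium), and SN2 allylation at the unhindered primary carbon of prenyl bromide gives the linear prenyl group.

**Step 8**
Reactants: 10 1,5-dibromo-2,4-bis(methoxymethoxy)-3-(3-methylbut-2-en-1-yl)benzene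
Product: 13 5-bromo-2,4-bis(methoxymethoxy)-3-(3-methylbut-2-en-1-yl)phenol, via aryllithium 11 (not isolated), via dimethyl arylboronate 12 (not isolated)
Conditions: n-BuLi (1.0 equiv), THF, −78 °C; B(OMe)3, −78 °C to rt; 30% H2O2, aq NaOH, 0 °C to rt
Reagents that add atoms: hydrogen peroxide, OO
Why: mono bromine–lithium exchange of the symmetrical dibromide, borylation and boronate oxidation (1,2-aryl shift to oxygen) put the oxygen exactly where a bromine was, and alkaline peroxide leaves the isolated alkene alone.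

**Step 9**
Reactants: 13 5-bromo-2,4-bis(methoxymethoxy)-3-(3-methylbut-2-en-1-yl)phenol
Product: 14 1-bromo-2,4-bis(methoxymethoxy)-3-(3-methylbut-2-en-1-yl)-5-[(2-methylbut-3-yn-2-yl)oxy]benzene
Conditions: 3-chloro-3-methylbut-1-yne (1.5 equiv), DBU, CuCl2·2H2O (1 mol %), MeCN, 0 °C to rt
Reagents that add atoms: 3-chloro-3-methylbut-1-yne, CC(C)(Cl)C#C
Why: copper-catalysed O-alkylation of the phenol with the tertiary propargylic chloride gives the 1,1-dimethylpropargyl aryl ether under mild base.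

**Step 10**
Reactants: 14 1-bromo-2,4-bis(methoxymethoxy)-3-(3-methylbut-2-en-1-yl)-5-[(2-methylbut-3-yn-2-yl)oxy]benzene
Product: 16 5-bromo-6,8-bis(methoxymethoxy)-2,2-dimethyl-7-(3-methylbut-2-en-1-yl)-2H-chromene, via allenylphenol 15 (not isolated)
Conditions: xylenes, 140 °C
Reagents that add atoms: none
Why: aromatic propargyl Claisen rearrangement to the only free ortho carbon, then 1,5-H shift and oxa-6π electrocyclisation, builds the 2,2-dimethyl-2H-pyran ring with unambiguous regiochemistry.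

**Step 11**
Reactants: 16 5-bromo-6,8-bis(methoxymethoxy)-2,2-dimethyl-7-(3-methylbut-2-en-1-yl)-2H-chromene
Product: 18 2-[6,8-bis(methoxymethoxy)-2,2-dimethyl-7-(3-methylbut-2-en-1-yl)-2H-chromen-5-yl]-4,4,5,5-tetramethyl-1,3,2-dioxaborolane, via chromenyllithium 17 (not isolated)
Conditions: n-BuLi (1.1 equiv), THF, −78 °C; i-PrOBpin (1.5 equiv), −78 °C to rt
Reagents that add atoms: 2-isopropoxy-4,4,5,5-tetramethyl-1,3,2-dioxaborolane, CC(C)OB1OC(C)(C)C(C)(C)O1
Why: bromine–lithium exchange at −78 °C is far faster than any deprotonation next to the prenyl or chromene groups, and borate trapping gives the pinacol boronate at the former C–Br carbon.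

**Step 12**
Reactants: 6 3-iodo-7-(methoxymethoxy)-6-(3-methylbut-2-en-1-yl)-4H-chromen-4-one; 18 2-[6,8-bis(methoxymethoxy)-2,2-dimethyl-7-(3-methylbut-2-en-1-yl)-2H-chromen-5-yl]-4,4,5,5-tetramethyl-1,3,2-dioxaborolane
Product: 19 3-[6,8-bis(methoxymethoxy)-2,2-dimethyl-7-(3-methylbut-2-en-1-yl)-2H-chromen-5-yl]-7-(methoxymethoxy)-6-(3-methylbut-2-en-1-yl)-4H-chromen-4-one
Conditions: Pd(OAc)2 (5 mol %), SPhos (10 mol %), K3PO4 (3 equiv), toluene/H2O 10:1, 80 °C
Reagents that add atoms: none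
Why: Suzuki–Miyaura coupling of a 3-iodochromone with an arylboronate is the standard isoflavone synthesis, and SPhos is chosen for the doubly ortho-substituted boronate.

**Step 13**
Reactants: 19 3-[6,8-bis(methoxymethoxy)-2,2-dimethyl-7-(3-methylbut-2-en-1-yl)-2H-chromen-5-yl]-7-(methoxymethoxy)-6-(3-methylbut-2-en-1-yl)-4H-chromen-4-one
Product: 21 racemic 3-[6,8-bis(methoxymethoxy)-2,2-dimethyl-7-(3-methylbut-2-en-1-yl)-2H-chromen-5-yl]-7-(methoxymethoxy)-6-(3-methylbut-2-en-1-yl)-2,3-dihydro-4H-chromen-4-one, via lithium enolate 20 (not isolated)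
Conditions: L-Selectride (1.2 equiv), THF, −78 °C; AcOH, −78 °C to rt
Reagents that add atoms: none
Why: conjugate (1,4) hydride reduction of the chromone gives an enolate that is immune to further reduction and is protonated to the racemic isoflavanone, with the isolated alkenes and chromene untouched.

**Step 14**
Reactants: 21 racemic 3-[6,8-bis(methoxymethoxy)-2,2-dimethyl-7-(3-methylbut-2-en-1-yl)-2H-chromen-5-yl]-7-(methoxymethoxy)-6-(3-methylbut-2-en-1-yl)-2,3-dihydro-4H-chromen-4-one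
Product: 22 (3R,4R)-3-[6,8-bis(methoxymethoxy)-2,2-dimethyl-7-(3-methylbut-2-en-1-yl)-2H-chromen-5-yl]-7-(methoxymethoxy)-6-(3-methylbut-2-en-1-yl)-3,4-dihydro-2H-chromen-4-ol (3,4-cis)
Conditions: ketoreductase (KRED, (3R)-selective enzyme picked from a screening panel), NADP+ (cat.), i-PrOH (15% v/v), K phosphate buffer pH 8.5, DMSO (20% v/v), 35 °C
Reagents that add atoms: none
Why: enzymatic dynamic reductive kinetic resolution, in which the benzylic α-centre racemises through the enol at pH 8.5 while the ketoreductase reduces only the (3R)-ketone with NADPH hydride delivered anti to the aryl group, so C3 and C4 are set together as the cis-(3R,4R) alcohol.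

**Step 15**
Reactants: 22 (3R,4R)-3-[6,8-bis(methoxymethoxy)-2,2-dimethyl-7-(3-methylbut-2-en-1-yl)-2H-chromen-5-yl]-7-(methoxymethoxy)-6-(3-methylbut-2-en-1-yl)-3,4-dihydro-2H-chromen-4-ol
Product: 24 lespecyrtin E3 (6aR,11aR), via pterocarpan bis-MOM ether 23 (not isolated)
Conditions: conc. aq HCl (cat.), MeOH/THF 3:1, 0 °C to 40 °C
Reagents that add atoms: none
Why: acid ionises the oxygen-stabilised benzylic alcohol and the 2′-oxygen closes the dihydrofuran ring in an SN1 cyclisation that can only give the cis-fused pterocarpan (so C3 fixes both centres as 6aR,11aR), while the same acid transfers the MOM groups to methanol.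

## Compound list

1 | 1-(5-bromo-2,4-dihydroxyphenyl)ethan-1-one | CC(=O)c1cc(Br)c(O)cc1O | starting material
2 | 1-[5-bromo-2-hydroxy-4-(methoxymethoxy)phenyl]ethan-1-one | CC(=O)c1cc(Br)c(OCOC)cc1O | intermediate
3 | 1-[2-hydroxy-4-(methoxymethoxy)-5-(prop-2-en-1-yl)phenyl]ethan-1-one | CC(=O)c1cc(CC=C)c(OCOC)cc1O | intermediate
4 | (2E)-3-(dimethylamino)-1-[2-hydroxy-4-(methoxymethoxy)-5-(prop-2-en-1-yl)phenyl]prop-2-en-1-one | CN(C)/C=C/C(=O)c1cc(CC=C)c(OCOC)cc1O | intermediate
5 | 3-iodo-7-(methoxymethoxy)-6-(prop-2-en-1-yl)-4H-chromen-4-one | O=c1c(I)coc2cc(OCOC)c(CC=C)cc12 | intermediate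
6 | 3-iodo-7-(methoxymethoxy)-6-(3-methylbut-2-en-1-yl)-4H-chromen-4-one | O=c1c(I)coc2cc(OCOC)c(CC=C(C)C)cc12 | intermediate
7 | 2,4,6-tribromobenzene-1,3-diol (2,4,6-tribromoresorcinol) | Oc1c(Br)cc(Br)c(O)c1Br | starting material
8 | 1,3,5-tribromo-2,4-bis(methoxymethoxy)benzene | COCOc1c(Br)cc(Br)c(OCOC)c1Br | intermediate
9 | [3,5-dibromo-2,6-bis(methoxymethoxy)phenyl]lithium | [Li]c1c(OCOC)c(Br)cc(Br)c1OCOC | intermediate (not isolated)
10 | 1,5-dibromo-2,4-bis(methoxymethoxy)-3-(3-methylbut-2-en-1-yl)benzene | COCOc1c(Br)cc(Br)c(OCOC)c1CC=C(C)C | intermediate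
11 | [5-bromo-2,4-bis(methoxymethoxy)-3-(3-methylbut-2-en-1-yl)phenyl]lithium | [Li]c1cc(Br)c(OCOC)c(CC=C(C)C)c1OCOC | intermediate (not isolated)
12 | dimethyl [5-bromo-2,4-bis(methoxymethoxy)-3-(3-methylbut-2-en-1-yl)phenyl]boronate | COB(OC)c1cc(Br)c(OCOC)c(CC=C(C)C)c1OCOC | intermediate (not isolated)
13 | 5-bromo-2,4-bis(methoxymethoxy)-3-(3-methylbut-2-en-1-yl)phenol | Oc1cc(Br)c(OCOC)c(CC=C(C)C)c1OCOC | intermediate
14 | 1-bromo-2,4-bis(methoxymethoxy)-3-(3-methylbut-2-en-1-yl)-5-[(2-methylbut-3-yn-2-yl)oxy]benzene | C#CC(C)(C)Oc1cc(Br)c(OCOC)c(CC=C(C)C)c1OCOC | intermediate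
15 | 3-bromo-4,6-bis(methoxymethoxy)-2-(3-methylbuta-1,2-dien-1-yl)-5-(3-methylbut-2-en-1-yl)phenol | CC(C)=C=Cc1c(O)c(OCOC)c(CC=C(C)C)c(OCOC)c1Br | intermediate (not isolated)
16 | 5-bromo-6,8-bis(methoxymethoxy)-2,2-dimethyl-7-(3-methylbut-2-en-1-yl)-2H-chromene | COCOc1c(Br)c2C=CC(C)(C)Oc2c(OCOC)c1CC=C(C)C | intermediate
17 | [6,8-bis(methoxymethoxy)-2,2-dimethyl-7-(3-methylbut-2-en-1-yl)-2H-chromen-5-yl]lithium | [Li]c1c(OCOC)c(CC=C(C)C)c(OCOC)c2OC(C)(C)C=Cc12 | intermediate (not isolated)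
18 | 2-[6,8-bis(methoxymethoxy)-2,2-dimethyl-7-(3-methylbut-2-en-1-yl)-2H-chromen-5-yl]-4,4,5,5-tetramethyl-1,3,2-dioxaborolane | CC1(C)OB(OC1(C)C)c1c(OCOC)c(CC=C(C)C)c(OCOC)c2OC(C)(C)C=Cc12 | intermediate
19 | 3-[6,8-bis(methoxymethoxy)-2,2-dimethyl-7-(3-methylbut-2-en-1-yl)-2H-chromen-5-yl]-7-(methoxymethoxy)-6-(3-methylbut-2-en-1-yl)-4H-chromen-4-one | O=c1c(-c2c(OCOC)c(CC=C(C)C)c(OCOC)c3OC(C)(C)C=Cc23)coc2cc(OCOC)c(CC=C(C)C)cc12 | intermediate
20 | lithium 3-[6,8-bis(methoxymethoxy)-2,2-dimethyl-7-(3-methylbut-2-en-1-yl)-2H-chromen-5-yl]-7-(methoxymethoxy)-6-(3-methylbut-2-en-1-yl)-2H-chromen-4-olate | [Li]OC1=C(c2c(OCOC)c(CC=C(C)C)c(OCOC)c3OC(C)(C)C=Cc23)COc2cc(OCOC)c(CC=C(C)C)cc12 | intermediate (not isolated)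
21 | racemic 3-[6,8-bis(methoxymethoxy)-2,2-dimethyl-7-(3-methylbut-2-en-1-yl)-2H-chromen-5-yl]-7-(methoxymethoxy)-6-(3-methylbut-2-en-1-yl)-2,3-dihydro-4H-chromen-4-one | O=C1c2cc(CC=C(C)C)c(OCOC)cc2OCC1c1c(OCOC)c(CC=C(C)C)c(OCOC)c2OC(C)(C)C=Cc12 | intermediate
22 | (3R,4R)-3-[6,8-bis(methoxymethoxy)-2,2-dimethyl-7-(3-methylbut-2-en-1-yl)-2H-chromen-5-yl]-7-(methoxymethoxy)-6-(3-methylbut-2-en-1-yl)-3,4-dihydro-2H-chromen-4-ol | CC(C)=CCc1cc2c(cc1OCOC)OC[C@@H](c1c(OCOC)c(CC=C(C)C)c(OCOC)c3OC(C)(C)C=Cc13)[C@H]2O | intermediate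
23 | (6aR,11aR)-3,9-bis-O-(methoxymethyl) ether of lespecyrtin E3 | CC(C)=CCc1cc2c(cc1OCOC)OC[C@H]1c3c4c(c(OCOC)c(CC=C(C)C)c3O[C@@H]21)OC(C)(C)C=C4 | intermediate (not isolated)
24 | lespecyrtin E3, (6aR,11aR) | CC(C)=CCc1cc2c(cc1O)OC[C@H]1c3c4c(c(O)c(CC=C(C)C)c3O[C@@H]21)OC(C)(C)C=C4 | target

## Summary

Total step count: 15.
Longest linear sequence: 10 steps (7 → 8 → 10 → 13 → 14 → 16 → 18 → 19 → 21 → 22 → 24; steps 6–15).

Three steps most likely to fail:

**Step 14 (enzymatic reduction).** The isoflavanone is large, lipophilic and hindered, and no panel enzyme may accept it with useful rate or (3R)-selectivity. Only the C3 selectivity matters, since either C4 epimer converges on the cis-pterocarpan in step 15. The fallback sets out from 21 and comes back at 22. It replaces the enzyme by Noyori–Ikariya asymmetric transfer hydrogenation with dynamic kinetic resolution: RuCl[(R,R)-TsDPEN](p-cymene), HCO2H/Et3N 5:2, EtOAc, 40 °C. The (R,R) catalyst gives the 4R alcohol and the base racemises C3, so the same cis-(3R,4R) alcohol is formed. No compound outside the list is made (none F0).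

**Step 12 (Suzuki coupling).** The boronate 18 is electron-rich and carries two ortho substituents, so slow transmetalation, protodeboronation and base opening of the iodochromone can compete. The fallback sets out from 13 (and uses 6) and comes back at 19. It makes the biaryl bond before the pyran ring exists, so the boronate has only one ortho substituent.
- 13 is silylated (TIPSCl, imidazole, DMF) to the aryl triisopropylsilyl ether F1.
- Br–Li exchange (n-BuLi, THF, −78 °C) and i-PrOBpin give the silyloxy arylboronate F2.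
- Suzuki coupling with 6 (Pd(dppf)Cl2, K2CO3, dioxane/H2O, 80 °C) gives the 5′-silyloxy isoflavone F3.
- TBAF (THF, 0 °C) frees the 5′-hydroxy isoflavone F4.
- Copper-catalysed alkylation with 3-chloro-3-methylbut-1-yne (DBU, CuCl2 cat., MeCN) gives the isoflavone propargyl ether F5.
- Heating (xylenes, 140 °C) runs the same Claisen/electrocyclisation onto C6′, the only free ortho carbon, and gives 19.

**Step 15 (acid end-game).** Hot methanolic acid can cyclise the free ortho-prenylphenols to chromans or hydrate the chromene before all three MOM groups are gone. The fallback sets out from 22 and comes back at 24. It separates ring closure from deprotection.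
- 22 is cyclised under aprotic Lewis-acid catalysis (BF3·OEt2 5 mol %, MeOH 3 equiv as scavenger, CH2Cl2, −40 °C). The 2′-MOM oxygen captures the benzylic cation and sheds its MOM group, and the bis-MOM pterocarpan 23 is isolated.
- The two remaining aryl MOM ethers are removed without protic acid (TMSOTf, 2,2′-bipyridyl, CH2Cl2, 0 °C; then H2O) to give 24.

No compound outside the list is made (none F0).

## Further compounds

F0 | step 14 | none | none
F1 | step 12 | [5-bromo-2,4-bis(methoxymethoxy)-3-(3-methylbut-2-en-1-yl)phenoxy]tri(propan-2-yl)silane | CC(C)[Si](Oc1cc(Br)c(OCOC)c(CC=C(C)C)c1OCOC)(C(C)C)C(C)C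
F2 | step 12 | 2-[2,4-bis(methoxymethoxy)-3-(3-methylbut-2-en-1-yl)-5-{[tri(propan-2-yl)silyl]oxy}phenyl]-4,4,5,5-tetramethyl-1,3,2-dioxaborolane | CC(C)[Si](Oc1cc(B2OC(C)(C)C(C)(C)O2)c(OCOC)c(CC=C(C)C)c1OCOC)(C(C)C)C(C)C
F3 | step 12 | 3-[2,4-bis(methoxymethoxy)-3-(3-methylbut-2-en-1-yl)-5-{[tri(propan-2-yl)silyl]oxy}phenyl]-7-(methoxymethoxy)-6-(3-methylbut-2-en-1-yl)-4H-chromen-4-one | O=c1c(-c2cc(O[Si](C(C)C)(C(C)C)C(C)C)c(OCOC)c(CC=C(C)C)c2OCOC)coc2cc(OCOC)c(CC=C(C)C)cc12
F4 | step 12 | 3-[5-hydroxy-2,4-bis(methoxymethoxy)-3-(3-methylbut-2-en-1-yl)phenyl]-7-(methoxymethoxy)-6-(3-methylbut-2-en-1-yl)-4H-chromen-4-one | O=c1c(-c2cc(O)c(OCOC)c(CC=C(C)C)c2OCOC)coc2cc(OCOC)c(CC=C(C)C)cc12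
F5 | step 12 | 3-{2,4-bis(methoxymethoxy)-3-(3-methylbut-2-en-1-yl)-5-[(2-methylbut-3-yn-2-yl)oxy]phenyl}-7-(methoxymethoxy)-6-(3-methylbut-2-en-1-yl)-4H-chromen-4-one | O=c1c(-c2cc(OC(C)(C)C#C)c(OCOC)c(CC=C(C)C)c2OCOC)coc2cc(OCOC)c(CC=C(C)C)cc12
F0 | step 15 | none | none
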